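**Retrosynthetic overview**
1. Last operation, both heterocycles in one flask: the target is cut at the aryl–alkyne bond, the lactone C3–O bond and the oxolane C2–O bond, giving 3-chloro-4,6-dihydroxy-2-iodobenzoic acid and an acyclic (R)-hydroxy trans-dienyl epoxide that ends in a terminal alkyne.
2. Epoxy dienyne ⇒ γ,δ-epoxy enal + propargyl phosphonate (E-selective olefination); epoxy enal ⇒ δ-hydroxy enal by catalyst-controlled epoxidation and Wittig reaction in the same flask.
3. δ-Hydroxy enal ⇒ (R)-pent-4-en-2-ol + crotonaldehyde (cross-metathesis); C5 of the oxolane comes from the pool, C2 and C3 from the epoxide.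
4. Iodo acid ⇒ 1-iodo-3,5-dimethoxybenzene by formylation, chlorination, oxidation and demethylation.
5. Ring order: benzene ring bought; oxolane first, pyranone second, both closed in the final flask.

Assumption: compounds 1, 7, 8, 10 and 13 are taken as catalogue chemicals; the target is the (2S,3S,5R)-oxolane (all-cis) with both chain double bonds E.

**Step 1**
Reactants: 1 1-iodo-3,5-dimethoxybenzene
Product: 3 2-iodo-4,6-dimethoxybenzaldehyde, via iminium chloride 2 (not isolated)
Conditions: POCl3 (1.5 equiv), DMF, 0 → 90 °C; then ice–water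
Reagents that add atoms: N,N-dimethylformamide CN(C)C=O; water O
Why: Vilsmeier–Haack formylation; the chloroiminium ion attacks the carbon para to one methoxy and ortho to the other (next to iodine) in preference to the doubly flanked carbon between the two methoxy groups, as the bromo analogue does.

**Step 2**
Reactants: 3 2-iodo-4,6-dimethoxybenzaldehyde
Product: 4 3-chloro-2-iodo-4,6-dimethoxybenzaldehyde
Conditions: NCS (1.05 equiv), DMF, rt → 50 °C
Reagents that add atoms: N-chlorosuccinimide O=C1CCC(=O)N1Cl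
Why: Electrophilic aromatic chlorination goes to C3 (para to the 6-methoxy, ortho to the 4-methoxy) in preference to C5 between the two methoxy groups, the same preference that 2,4-dimethoxy-6-methylbenzaldehyde shows.

**Step 3**
Reactants: 4 3-chloro-2-iodo-4,6-dimethoxybenzaldehyde
Product: 5 3-chloro-2-iodo-4,6-dimethoxybenzoic acid
Conditions: NaClO2, 35% H2O2, NaH2PO4, MeCN–H2O, 10 °C → rt
Reagents that add atoms: sodium chlorite [Na+].[O-]Cl=O
Why: Lindgren–Pinnick chlorite oxidation of the aldehyde; hydrogen peroxide destroys the hypochlorite formed, so the electron-rich ring is not chlorinated a second time.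

**Step 4**
Reactants: 5 3-chloro-2-iodo-4,6-dimethoxybenzoic acid
Product: 6 3-chloro-4,6-dihydroxy-2-iodobenzoic acid
Conditions: BBr3 (4 equiv), CH2Cl2, −78 °C → rt; then H2O
Reagents that add atoms: none
Why: Lewis-acid cleavage of both aryl methyl ethers with BBr3; the halogens sit meta to the oxygens and are not displaced, and staying at or below room temperature avoids decarboxylation of the resorcylic acid.

**Step 5**
Reactants: 7 (2R)-pent-4-en-2-ol; 8 (2E)-but-2-enal
Product: 9 (2E,5R)-5-hydroxyhex-2-enal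
Conditions: 8 (5 equiv), second-generation Hoveyda–Grubbs catalyst RuCl2(=CH-C6H4-2-OiPr)(H2IMes) (2 mol %), CH2Cl2, 40 °C
Reagents that add atoms: none
Why: Olefin cross-metathesis of a terminal alkene with an excess of the electron-poor enal gives the E-enal with loss of propene; the free carbinol is tolerated and its stereocentre is not touched.

**Step 6**
Reactants: 9 (2E,5R)-5-hydroxyhex-2-enal; 10 2-(triphenylphosphoranylidene)acetaldehyde
Product: 12 (2E)-3-[(2S,3S)-3-[(2R)-2-hydroxypropyl]oxiran-2-yl]prop-2-enal, via epoxy aldehyde 11 (not isolated)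
Conditions: (R)-2-[bis(3,5-bis(trifluoromethyl)phenyl)(trimethylsilyloxy)methyl]pyrrolidine (10 mol %), 35% aq H2O2 (1.2 equiv), CH2Cl2, rt, 4 h; then 10 (1.3 equiv), rt, 12 h
Reagents that add atoms: hydrogen peroxide OO
Why: Iminium-activated nucleophilic epoxidation (Jørgensen type) in which the (R)-diarylprolinol silyl ether shields one face of the E-iminium ion, so the trans-(2R,3S)-epoxy aldehyde is set by the catalyst (the remote carbinol has little influence), and the stabilised ylide then gives the E-enal by Wittig reaction before the labile epoxy aldehyde has to be handled.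

**Step 7**
Reactants: 12 (2E)-3-[(2S,3S)-3-[(2R)-2-hydroxypropyl]oxiran-2-yl]prop-2-enal; 13 diethyl [3-(trimethylsilyl)prop-2-yn-1-yl]phosphonate
Product: 15 (2R)-1-[(2S,3S)-3-[(1E,3E)-hexa-1,3-dien-5-yn-1-yl]oxiran-2-yl]propan-2-ol, via silyl dienyne 14 (not isolated)
Conditions: 13 (2.2 equiv), LiN(SiMe3)2 (2.2 equiv), THF, −78 → 0 °C; then K2CO3 (cat.), MeOH, rt
Reagents that add atoms: none
Why: Horner–Wadsworth–Emmons olefination with the lithiated propargyl phosphonate is 1,2- and E-selective and leaves the epoxide alone at low temperature (the extra equivalent of anion covers the free hydroxyl), and methanolysis then removes the alkynyl silyl group; 15 is purified on triethylamine-deactivated silica and used at once.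

**Step 8**
Reactants: 6 3-chloro-4,6-dihydroxy-2-iodobenzoic acid; 15 (2R)-1-[(2S,3S)-3-[(1E,3E)-hexa-1,3-dien-5-yn-1-yl]oxiran-2-yl]propan-2-ol
Product: 18 5-chloro-6,8-dihydroxy-3-[(1E,3E)-4-[(2S,3S,5R)-3-hydroxy-5-methyloxolan-2-yl]buta-1,3-dien-1-yl]-1H-isochromen-1-one, via oxolane dienyne 16 (not isolated), via alkynylbenzoic acid 17 (not isolated)
Conditions: Pd(PPh3)4 (5 mol %), degassed THF, rt, 30 min; then 6, CuI (10 mol %), Et3N (6 equiv), EtOH, rt → 60 °C
Reagents that add atoms: none
Why: Proposed new method: one charge of zerovalent palladium runs two known cycles in one flask — it first ionises the dienyl epoxide with inversion and the C5 hydroxyl closes on the syn π-allyl terminus anti to palladium, so C2 forms with net retention and the oxolane comes out 2,3-cis and 2,5-cis with the diene still E,E (Tsuji–Trost etherification); the same catalyst with CuI then joins the terminal alkyne to the aryl iodide (Sonogashira coupling), and the triethylammonium carboxylate of 17 adds 6-endo-dig to the metal-activated alkyne because the dienyl group stabilises positive charge at the distal alkyne carbon and the protic medium disfavours the 5-exo phthalide; the closest known reactions are the palladium-catalysed cyclisation of hydroxy vinyl epoxides to cis-2-vinyl-3-hydroxy cyclic ethers and the one-pot Sonogashira coupling/lactonisation of 2-iodobenzoic acids to 3-substituted isocoumarins.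

**Compound list**
1 | 1-iodo-3,5-dimethoxybenzene | COc1cc(I)cc(OC)c1 | starting material
2 | N-[(2-iodo-4,6-dimethoxyphenyl)methylidene]-N-methylmethanaminium chloride | COc1cc(OC)c(C=[N+](C)C)c(I)c1.[Cl-] | intermediate
3 | 2-iodo-4,6-dimethoxybenzaldehyde | COc1cc(OC)c(C=O)c(I)c1 | intermediate
4 | 3-chloro-2-iodo-4,6-dimethoxybenzaldehyde | COc1cc(OC)c(C=O)c(I)c1Cl | intermediate
5 | 3-chloro-2-iodo-4,6-dimethoxybenzoic acid | COc1cc(OC)c(C(=O)O)c(I)c1Cl | intermediate
6 | 3-chloro-4,6-dihydroxy-2-iodobenzoic acid | Oc1cc(O)c(C(=O)O)c(I)c1Cl | intermediate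
7 | (2R)-pent-4-en-2-ol | C[C@@H](O)CC=C | starting material
8 | (2E)-but-2-enal | C/C=C/C=O | starting material
9 | (2E,5R)-5-hydroxyhex-2-enal | C[C@@H](O)C/C=C/C=O | intermediate
10 | 2-(triphenylphosphoranylidene)acetaldehyde | O=CC=P(c1ccccc1)(c1ccccc1)c1ccccc1 | starting material
11 | (2R,3S)-3-[(2R)-2-hydroxypropyl]oxirane-2-carbaldehyde | C[C@@H](O)C[C@@H]1O[C@H]1C=O | intermediate
12 | (2E)-3-[(2S,3S)-3-[(2R)-2-hydroxypropyl]oxiran-2-yl]prop-2-enal | C[C@@H](O)C[C@@H]1O[C@H]1/C=C/C=O | intermediate
13 | diethyl [3-(trimethylsilyl)prop-2-yn-1-yl]phosphonate | CCOP(=O)(CC#C[Si](C)(C)C)OCC | starting material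
14 | (2R)-1-[(2S,3S)-3-[(1E,3E)-6-(trimethylsilyl)hexa-1,3-dien-5-yn-1-yl]oxiran-2-yl]propan-2-ol | C[C@@H](O)C[C@@H]1O[C@H]1/C=C/C=C/C#C[Si](C)(C)C | intermediate
15 | (2R)-1-[(2S,3S)-3-[(1E,3E)-hexa-1,3-dien-5-yn-1-yl]oxiran-2-yl]propan-2-ol | C[C@@H](O)C[C@@H]1O[C@H]1/C=C/C=C/C#C | intermediate
16 | (2S,3S,5R)-2-[(1E,3E)-hexa-1,3-dien-5-yn-1-yl]-5-methyloxolan-3-ol | C[C@@H]1C[C@H](O)[C@H](/C=C/C=C/C#C)O1 | intermediate
17 | 3-chloro-4,6-dihydroxy-2-[(3E,5E)-6-[(2S,3S,5R)-3-hydroxy-5-methyloxolan-2-yl]hexa-3,5-dien-1-yn-1-yl]benzoic acid | C[C@@H]1C[C@H](O)[C@H](/C=C/C=C/C#Cc2c(Cl)c(O)cc(O)c2C(=O)O)O1 | intermediate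
18 | 5-chloro-6,8-dihydroxy-3-[(1E,3E)-4-[(2S,3S,5R)-3-hydroxy-5-methyloxolan-2-yl]buta-1,3-dien-1-yl]-1H-isochromen-1-one (CNP0086741.3) | C[C@@H]1C[C@H](O)[C@H](/C=C/C=C/c2cc3c(Cl)c(O)cc(O)c3c(=O)o2)O1 | target

**Totals**
Total step count: 8. Longest linear sequence: 5 (steps 1, 2, 3, 4, 8).

**Three steps most likely to fail**

Step 8. The two palladium cycles may interfere, or the acid may close 5-exo to the ylidene phthalide. The fallback closes the oxolane before chain extension and uses a π-acid for the lactone. It sets out from 12: Pd(PPh3)4 (2 mol %) in THF at rt closes the ring at the epoxy-enal stage to give (2E)-3-[(2S,3S,5R)-3-hydroxy-5-methyloxolan-2-yl]prop-2-enal F1. Olefination with lithiated 13 gives (2S,3S,5R)-5-methyl-2-[(1E,3E)-6-(trimethylsilyl)hexa-1,3-dien-5-yn-1-yl]oxolan-3-ol F2, and K2CO3 in MeOH gives 16, now isolated. Copper-free Sonogashira coupling of 16 with 6 (Pd(PPh3)4, Et3N, DMF, rt) is stopped at the acid 17, and Au(NTf2)(PPh3) (2 mol %) in CH2Cl2 closes it 6-endo. The fallback comes back to the route at 18.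

Step 7. The new double bond may form with poor E/Z ratio, the epoxy enal may not survive the strong base, or 15 may be lost on isolation. The fallback sets out from 12: a second Wittig reaction with 10 (toluene, 60 °C) gives (2E,4E)-5-[(2S,3S)-3-[(2R)-2-hydroxypropyl]oxiran-2-yl]penta-2,4-dienal F3, with the E geometry fixed by the stabilised ylide. Ohira–Bestmann homologation (dimethyl (1-diazo-2-oxopropyl)phosphonate, K2CO3, MeOH, 0 °C → rt) then turns the aldehyde into the terminal alkyne. The fallback comes back to the route at 15.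

Step 6. The hydroxy enal may isomerise and cyclise under amine catalysis, the epoxy aldehyde may degrade, or the diastereomer ratio may be too low. The fallback sets out from 7: cross-metathesis with (2Z)-but-2-ene-1,4-diol (same ruthenium catalyst) gives (2E,5R)-hex-2-ene-1,5-diol F4. Sharpless asymmetric epoxidation (Ti(OiPr)4, L-(+)-diethyl tartrate, t-BuOOH, 4 Å sieves, CH2Cl2, −20 °C) gives (2R)-1-[(2S,3S)-3-(hydroxymethyl)oxiran-2-yl]propan-2-ol F5 under reagent control. TEMPO with PhI(OAc)2 oxidises only the primary alcohol. The fallback comes back to the route at 11, which is taken on with 10 to 12 as in step 6.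

**Further compounds**
F1 | step 8 | (2E)-3-[(2S,3S,5R)-3-hydroxy-5-methyloxolan-2-yl]prop-2-enal | C[C@@H]1C[C@H](O)[C@H](/C=C/C=O)O1
F2 | step 8 | (2S,3S,5R)-5-methyl-2-[(1E,3E)-6-(trimethylsilyl)hexa-1,3-dien-5-yn-1-yl]oxolan-3-ol | C[C@@H]1C[C@H](O)[C@H](/C=C/C=C/C#C[Si](C)(C)C)O1
F3 | step 7 | (2E,4E)-5-[(2S,3S)-3-[(2R)-2-hydroxypropyl]oxiran-2-yl]penta-2,4-dienal | C[C@@H](O)C[C@@H]1O[C@H]1/C=C/C=C/C=O
F4 | step 6 | (2E,5R)-hex-2-ene-1,5-diol | C[C@@H](O)C/C=C/CO
F5 | step 6 | (2R)-1-[(2S,3S)-3-(hydroxymethyl)oxiran-2-yl]propan-2-ol | C[C@@H](O)C[C@@H]1O[C@H]1CO
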